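**Plan**
- Cuts: the two O-protecting groups come off last. The C3–acyl bond goes back to a C3 stannane and (R)-2-silyloxy-3-methylbutanoyl chloride. The C3=C4 enol ether goes back to a δ-lactone, and C4a–H to a C4=C4a enoate. C1–C7a and O2–C3 are cut together at the end.
- Enabling feature: in the cyclopenta[c]pyran ring, C1–O2 is the former C=O of a coumarin-3-carbaldehyde. C7a–C4a–C4–C3 is the backbone of an ester silyl dienolate (C7a=C4a–C4=C3) whose γ-carbon C7a adjoins the C7 methyl stereocentre. One carbonyl [4+2] therefore joins both halves and closes the pyran ring.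
- Ring order forward: cyclopentene by ene-ynoate metathesis, coumarin in a separate branch, pyran ring in the hetero-Diels–Alder step. The hydroxy-acyl chain is attached last by Stille acylation.
- Stereochemistry: C7 comes from (S)-β-citronellene. C7a (anti to the C7 methyl) and C1 (coumarin exo) are set in the cycloaddition. C4a is set by hydrogenation on the face of H7a. The carbinol carbon comes from (R)-2-hydroxy-3-methylbutanoic acid.

Key step: step 9

Remark on numbering: C1, O2, C3, C4, C4a, C5–C7, C7a are the cyclopenta[c]pyran positions of the target; primed numbers are coumarin positions.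
Assumption: the geometry of the silyl ketene acetal and the C4 configuration of the saturated lactone do not matter, because C3 becomes a carbonyl carbon and C4 becomes sp2 again later.

Step 1
Reactants: 1 (S)-β-citronellene
Product: 3 (4S)-4-methylhex-5-enal, via ozonide 2 (not isolated)
Conditions: O3, CH2Cl2, −78 °C (Sudan Red 7B end point); Me2S, −78 °C → rt
Reagents that add atoms: ozone, [O-][O+]=O
Why: Chemoselective ozonolysis with reductive work-up, in which electrophilic ozone cleaves the electron-rich trisubstituted alkene far faster than the vinyl group and leaves the stereocentre untouched.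

Step 2
Reactants: 3 (4S)-4-methylhex-5-enal
Product: 4 (3S)-3-methylhept-1-en-6-yne
Conditions: MeC(O)C(N2)P(O)(OMe)2, K2CO3, MeOH, 0 °C → rt
Reagents that add atoms: dimethyl (1-diazo-2-oxopropyl)phosphonate, CC(=O)C(=[N+]=[N-])P(=O)(OC)OC
Why: Seyferth–Gilbert homologation in the Ohira–Bestmann variant converts the aldehyde into the terminal alkyne under mild carbonate conditions, and the remote stereocentre cannot epimerise.

Step 3
Reactants: 4 (3S)-3-methylhept-1-en-6-yne
Product: 6 methyl (6S)-6-methyloct-7-en-2-ynoate, via lithium acetylide 5 (not isolated)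
Conditions: n-BuLi, THF, −78 °C; ClCO2Me, −78 → 0 °C
Reagents that add atoms: methyl chloroformate, COC(=O)Cl
Why: Deprotonation of the terminal alkyne and C-acylation of the lithium acetylide with a chloroformate is the standard route to alk-2-ynoates.

Step 4
Reactants: 6 methyl (6S)-6-methyloct-7-en-2-ynoate
Product: 7 methyl 2-[(3S)-3-methylcyclopent-1-en-1-yl]prop-2-enoate
Conditions: Grubbs II (5 mol %), ethylene (1 atm), CH2Cl2, 40 °C; used directly
Reagents that add atoms: none
Why: Exo-mode ring-closing enyne metathesis of a 1,6-ene-ynoate, an established substrate class, forms the C4a=C7a ring alkene and moves the CH2 terminus onto the ester-bearing carbon, with ethylene speeding turnover of the ester-substituted carbene.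

Step 5
Reactants: 7 methyl 2-[(3S)-3-methylcyclopent-1-en-1-yl]prop-2-enoate
Product: 8 triethyl{[(1E)-1-methoxy-2-[(3S)-3-methylcyclopent-1-en-1-yl]prop-1-en-1-yl]oxy}silane
Conditions: Et3SiH, RhCl(PPh3)3 (1 mol %), toluene, 50 °C; bulb-to-bulb distillation
Reagents that add atoms: triethylsilane, CC[SiH](CC)CC
Why: Rhodium-catalysed 1,4-hydrosilylation of an α-substituted acrylate puts H on the CH2 terminus (the future C4 methyl) and silicon on the carbonyl oxygen, so the silyl ketene acetal forms without base, while the cross-conjugated trisubstituted ring alkene stays and the small methoxy group should end up on the inner side of the diene.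

Step 6
Reactants: 9 1-(2-hydroxy-6-methylphenyl)ethanone
Product: 11 4-hydroxy-5-methyl-2H-chromen-2-one, via sodium coumarin-4-olate 10 (not isolated)
Conditions: NaH, (EtO)2CO, toluene, 110 °C; aq. HCl
Reagents that add atoms: diethyl carbonate, CCOC(=O)OCC
Why: Claisen-type C-acylation of the ketone enolate with the carbonate, followed by lactonisation onto the phenol, is the classical 4-hydroxycoumarin synthesis and fixes the methyl group at C5′.

Step 7
Reactants: 11 4-hydroxy-5-methyl-2H-chromen-2-one
Product: 13 4-chloro-5-methyl-2-oxo-2H-chromene-3-carbaldehyde, via iminium chloride 12 (not isolated)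
Conditions: POCl3, DMF, 0 → 60 °C; ice-water
Reagents that add atoms: N,N-dimethylformamide, CN(C)C=O; phosphoryl chloride, O=P(Cl)(Cl)Cl; water, O
Why: Vilsmeier–Haack formylation at the nucleophilic C3′ with simultaneous exchange of the 4′-OH for chloride is the known behaviour of 4-hydroxycoumarins.

Step 8
Reactants: 13 4-chloro-5-methyl-2-oxo-2H-chromene-3-carbaldehyde
Product: 14 4-methoxy-5-methyl-2-oxo-2H-chromene-3-carbaldehyde
Conditions: NaOMe (1 equiv), MeOH–THF, −10 °C
Reagents that add atoms: sodium methoxide, C[O-].[Na+]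
Why: Addition–elimination (vinylogous acyl substitution) of methoxide at C4′, which is activated by both the lactone and the formyl group, replaces chloride faster than either carbonyl is attacked irreversibly.

Step 9
Reactants: 8 triethyl{[(1E)-1-methoxy-2-[(3S)-3-methylcyclopent-1-en-1-yl]prop-1-en-1-yl]oxy}silane; 14 4-methoxy-5-methyl-2-oxo-2H-chromene-3-carbaldehyde
Product: 16 (1R,7S,7aR)-1-(4-methoxy-5-methyl-2-oxo-2H-chromen-3-yl)-4,7-dimethyl-5,6,7,7a-tetrahydrocyclopenta[c]pyran-3(1H)-one, via orthoester cycloadduct 15 (not isolated)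
Conditions: Eu(fod)3 (10 mol %), 4 Å MS, CH2Cl2, −20 °C → rt; then TFA (10 mol %), 0 °C
Reagents that add atoms: none
Why: Eu(III) chelates the formyl oxygen and the neighbouring C2′ carbonyl oxygen, and the activated C1=O2 unit adds across C7a and C3 of the cisoid rotamer of 8 in an asynchronous [4+2] in which C1–C7a runs ahead of O2–C3, after which TFA collapses the mixed orthoester 15 to the lactone with loss of Et3SiOMe. The closest known reaction is the lanthanide- or Lewis-acid-catalysed carbonyl hetero-Diels–Alder reaction (a vinylogous Mukaiyama aldol–lactonisation in the stepwise limit) of Brassard-type 1-alkoxy-1-silyloxydienes with aldehydes to 5,6-dihydropyran-2-ones. The pyran ring closes as the six-membered ring of the cycloaddition, which in the stepwise limit is a 6-exo-trig attack of the C1 oxygen on C3. C7a is controlled by the C7 methyl group, which covers one face of the cyclopentene so that C1 bonds trans to it. C1 is controlled by the exo position of the coumarin: in the chelate the metal lies on the same side of the C=O bond as the aryl group, so the whole chelate turns away from the diene and only H1 lies endo, which places the coumarin trans to C7 (H1 and H7a anti), the pseudo-diequatorial and more stable arrangement. The step needs γ- over α-attack, reaction through the cisoid rotamer (which the ring does not lock) and attack at the formyl carbon rather than C4′; the fully substituted α-carbon C4 secures the first, the clash of the inner methoxy group with C5H2 in the transoid rotamer together with the 2,3-disubstitution of the diene secures the second, and the 4′-methoxy and peri 5′-methyl groups shielding C4′ secure the third.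

Step 10
Reactants: 16 (1R,7S,7aR)-1-(4-methoxy-5-methyl-2-oxo-2H-chromen-3-yl)-4,7-dimethyl-5,6,7,7a-tetrahydrocyclopenta[c]pyran-3(1H)-one
Product: 17 (1R,4S,4aS,7S,7aR)-1-(4-methoxy-5-methyl-2-oxo-2H-chromen-3-yl)-4,7-dimethylhexahydrocyclopenta[c]pyran-3(1H)-one
Conditions: H2 (20 bar), 10% Pd/C, EtOAc, rt
Reagents that add atoms: none
Why: Heterogeneous syn hydrogenation of the ring-fusion enoate should take place on the face carrying H7a, away from which C1 with its axial H1 is puckered, as is usual for hydrindenone-type ring-fusion alkenes that give cis-fused products, so C4a (and the transient C4 centre) are set cis to H7a while the push–pull, fully substituted coumarin alkene stays.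

Step 11
Reactants: 17 (1R,4S,4aS,7S,7aR)-1-(4-methoxy-5-methyl-2-oxo-2H-chromen-3-yl)-4,7-dimethylhexahydrocyclopenta[c]pyran-3(1H)-one
Product: 19 (1R,4aS,7S,7aR)-1-(4-methoxy-5-methyl-2-oxo-2H-chromen-3-yl)-4,7-dimethyl-1,4a,5,6,7,7a-hexahydrocyclopenta[c]pyran-3-yl diphenyl phosphate, via potassium lactone enolate 18 (not isolated)
Conditions: KHMDS, THF–HMPA, −78 °C; (PhO)2P(O)Cl
Reagents that add atoms: diphenyl chlorophosphate, O=P(Cl)(Oc1ccccc1)Oc1ccccc1
Why: Kinetic enolisation of the δ-lactone at C4, its only clearly acidic C–H, and O-phosphorylation give the cyclic ketene acetal phosphate, a known lactone activation that installs C3=C4, erases C4 and leaves C4a untouched.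

Step 12
Reactants: 19 (1R,4aS,7S,7aR)-1-(4-methoxy-5-methyl-2-oxo-2H-chromen-3-yl)-4,7-dimethyl-1,4a,5,6,7,7a-hexahydrocyclopenta[c]pyran-3-yl diphenyl phosphate
Product: 20 3-[(1R,4aS,7S,7aR)-4,7-dimethyl-3-(trimethylstannyl)-1,4a,5,6,7,7a-hexahydrocyclopenta[c]pyran-1-yl]-4-methoxy-5-methyl-2H-chromen-2-one
Conditions: (Me3Sn)2, Pd(PPh3)4 (10 mol %), LiCl, THF, 65 °C
Reagents that add atoms: hexamethylditin, C[Sn](C)(C)[Sn](C)(C)C
Why: Palladium(0)-catalysed stannylation of lactone-derived ketene acetal phosphates with hexamethylditin (oxidative addition into C–OP, transmetalation, reductive elimination) is established and is neutral enough for the coumarin.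

Step 13
Reactants: 21 (R)-2-hydroxy-3-methylbutanoic acid
Product: 22 tert-butyldimethylsilyl (2R)-2-[(tert-butyldimethylsilyl)oxy]-3-methylbutanoate
Conditions: TBSCl (2.5 equiv), imidazole, DMF, rt
Reagents that add atoms: tert-butyldimethylsilyl chloride, CC(C)(C)[Si](C)(C)Cl
Why: Standard imidazole-promoted silylation covers the hydroxyl and carboxyl groups in one operation without touching the stereocentre.

Step 14
Reactants: 22 tert-butyldimethylsilyl (2R)-2-[(tert-butyldimethylsilyl)oxy]-3-methylbutanoate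
Product: 23 (2R)-2-[(tert-butyldimethylsilyl)oxy]-3-methylbutanoyl chloride
Conditions: (COCl)2, DMF (cat.), CH2Cl2, 0 °C → rt; used crude
Reagents that add atoms: oxalyl chloride, O=C(Cl)C(=O)Cl
Why: Direct conversion of a silyl ester into the acid chloride with oxalyl chloride and catalytic DMF runs under neutral conditions without free HCl or base, so the silyl ether and the α-stereocentre are kept.

Step 15
Reactants: 20 3-[(1R,4aS,7S,7aR)-4,7-dimethyl-3-(trimethylstannyl)-1,4a,5,6,7,7a-hexahydrocyclopenta[c]pyran-1-yl]-4-methoxy-5-methyl-2H-chromen-2-one; 23 (2R)-2-[(tert-butyldimethylsilyl)oxy]-3-methylbutanoyl chloride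
Product: 24 3-{(1R,4aS,7S,7aR)-3-[(2R)-2-[(tert-butyldimethylsilyl)oxy]-3-methylbutanoyl]-4,7-dimethyl-1,4a,5,6,7,7a-hexahydrocyclopenta[c]pyran-1-yl}-4-methoxy-5-methyl-2H-chromen-2-one
Conditions: Pd2(dba)3 (5 mol %), P(2-furyl)3 (20 mol %), toluene, 50 °C
Reagents that add atoms: none
Why: Stille acylation of an electron-rich α-alkoxyvinylstannane with an acid chloride, known for 1-stannyl glycals, forms the C3–acyl bond under base-free conditions that preserve the α-silyloxy stereocentre.

Step 16
Reactants: 24 3-{(1R,4aS,7S,7aR)-3-[(2R)-2-[(tert-butyldimethylsilyl)oxy]-3-methylbutanoyl]-4,7-dimethyl-1,4a,5,6,7,7a-hexahydrocyclopenta[c]pyran-1-yl}-4-methoxy-5-methyl-2H-chromen-2-one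
Product: 26 3-{(1R,4aS,7S,7aR)-3-[(2R)-2-[(tert-butyldimethylsilyl)oxy]-3-methylbutanoyl]-4,7-dimethyl-1,4a,5,6,7,7a-hexahydrocyclopenta[c]pyran-1-yl}-4-hydroxy-5-methyl-2H-chromen-2-one, via lithium coumarin-4-olate 25 (not isolated)
Conditions: LiCl, DMSO, 60 °C; dil. HCl
Reagents that add atoms: none
Why: SN2 dealkylation of a vinylogous methyl ester by chloride, as used for methyl tetronates and 4-methoxypyranones, releases the stabilised 4′-olate under nearly neutral conditions that spare the acyl enol ether, the silyl ether and the α-stereocentre.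

Step 17
Reactants: 26 3-{(1R,4aS,7S,7aR)-3-[(2R)-2-[(tert-butyldimethylsilyl)oxy]-3-methylbutanoyl]-4,7-dimethyl-1,4a,5,6,7,7a-hexahydrocyclopenta[c]pyran-1-yl}-4-hydroxy-5-methyl-2H-chromen-2-one
Product: 27 CNP0214255.1, 4-hydroxy-3-{(1R,4aS,7S,7aR)-3-[(2R)-2-hydroxy-3-methylbutanoyl]-4,7-dimethyl-1,4a,5,6,7,7a-hexahydrocyclopenta[c]pyran-1-yl}-5-methyl-2H-chromen-2-one
Conditions: HF·pyridine, pyridine, THF, 0 °C → rt
Reagents that add atoms: none
Why: Buffered fluoride desilylation removes the TBS ether without base, so the α-hydroxy ketone, the γ-acidic C4a–H and the C1–O2 bond are not disturbed.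

**Compound list**
1 | (S)-β-citronellene, (3S)-3,7-dimethylocta-1,6-diene | C=C[C@@H](C)CCC=C(C)C | starting material
2 | 3,3-dimethyl-5-[(3S)-3-methylpent-4-en-1-yl]-1,2,4-trioxolane (ozonide) | C=C[C@@H](C)CCC1OOC(C)(C)O1 | intermediate
3 | (4S)-4-methylhex-5-enal | C=C[C@@H](C)CCC=O | intermediate
4 | (3S)-3-methylhept-1-en-6-yne | C=C[C@@H](C)CCC#C | intermediate
5 | lithium (5S)-5-methylhept-6-en-1-yn-1-ide | C=C[C@@H](C)CCC#[C-].[Li+] | intermediate
6 | methyl (6S)-6-methyloct-7-en-2-ynoate | C=C[C@@H](C)CCC#CC(=O)OC | intermediate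
7 | methyl 2-[(3S)-3-methylcyclopent-1-en-1-yl]prop-2-enoate | C=C(C(=O)OC)C1=C[C@@H](C)CC1 | intermediate
8 | triethyl{[(1E)-1-methoxy-2-[(3S)-3-methylcyclopent-1-en-1-yl]prop-1-en-1-yl]oxy}silane | CO/C(O[Si](CC)(CC)CC)=C(/C)C1=C[C@@H](C)CC1 | intermediate
9 | 1-(2-hydroxy-6-methylphenyl)ethanone | CC(=O)c1c(C)cccc1O | starting material
10 | sodium 5-methyl-2-oxo-2H-chromen-4-olate | Cc1cccc2oc(=O)cc([O-])c12.[Na+] | intermediate
11 | 4-hydroxy-5-methyl-2H-chromen-2-one | Cc1cccc2oc(=O)cc(O)c12 | intermediate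
12 | N-[(4-chloro-5-methyl-2-oxo-2H-chromen-3-yl)methylidene]-N-methylmethanaminium chloride | C[N+](C)=Cc1c(Cl)c2c(C)cccc2oc1=O.[Cl-] | intermediate
13 | 4-chloro-5-methyl-2-oxo-2H-chromene-3-carbaldehyde | O=Cc1c(Cl)c2c(C)cccc2oc1=O | intermediate
14 | 4-methoxy-5-methyl-2-oxo-2H-chromene-3-carbaldehyde | COc1c(C=O)c(=O)oc2cccc(C)c12 | intermediate
15 | 4-methoxy-3-[(1R,7S,7aR)-3-methoxy-4,7-dimethyl-3-(triethylsilyloxy)-1,3,5,6,7,7a-hexahydrocyclopenta[c]pyran-1-yl]-5-methyl-2H-chromen-2-one (C3 undefined) | CC1=C2CC[C@H](C)[C@H]2[C@H](c2c(OC)c3c(C)cccc3oc2=O)OC1(OC)O[Si](CC)(CC)CC | intermediate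
16 | (1R,7S,7aR)-1-(4-methoxy-5-methyl-2-oxo-2H-chromen-3-yl)-4,7-dimethyl-5,6,7,7a-tetrahydrocyclopenta[c]pyran-3(1H)-one | CC1=C2CC[C@H](C)[C@H]2[C@H](c2c(OC)c3c(C)cccc3oc2=O)OC1=O | intermediate
17 | (1R,4S,4aS,7S,7aR)-1-(4-methoxy-5-methyl-2-oxo-2H-chromen-3-yl)-4,7-dimethylhexahydrocyclopenta[c]pyran-3(1H)-one | C[C@@H]1C(=O)O[C@@H](c2c(OC)c3c(C)cccc3oc2=O)[C@H]2[C@@H]1CC[C@@H]2C | intermediate
18 | potassium (1R,4aS,7S,7aR)-1-(4-methoxy-5-methyl-2-oxo-2H-chromen-3-yl)-4,7-dimethyl-1,4a,5,6,7,7a-hexahydrocyclopenta[c]pyran-3-olate | CC1=C([O-])O[C@@H](c2c(OC)c3c(C)cccc3oc2=O)[C@H]2[C@@H]1CC[C@@H]2C.[K+] | intermediate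
19 | (1R,4aS,7S,7aR)-1-(4-methoxy-5-methyl-2-oxo-2H-chromen-3-yl)-4,7-dimethyl-1,4a,5,6,7,7a-hexahydrocyclopenta[c]pyran-3-yl diphenyl phosphate | CC1=C(OP(=O)(Oc2ccccc2)Oc2ccccc2)O[C@@H](c2c(OC)c3c(C)cccc3oc2=O)[C@H]2[C@@H]1CC[C@@H]2C | intermediate
20 | 3-[(1R,4aS,7S,7aR)-4,7-dimethyl-3-(trimethylstannyl)-1,4a,5,6,7,7a-hexahydrocyclopenta[c]pyran-1-yl]-4-methoxy-5-methyl-2H-chromen-2-one | CC1=C([Sn](C)(C)C)O[C@@H](c2c(OC)c3c(C)cccc3oc2=O)[C@H]2[C@@H]1CC[C@@H]2C | intermediate
21 | (R)-2-hydroxy-3-methylbutanoic acid | CC(C)[C@@H](O)C(=O)O | starting material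
22 | tert-butyldimethylsilyl (2R)-2-[(tert-butyldimethylsilyl)oxy]-3-methylbutanoate | CC(C)[C@@H](O[Si](C)(C)C(C)(C)C)C(=O)O[Si](C)(C)C(C)(C)C | intermediate
23 | (2R)-2-[(tert-butyldimethylsilyl)oxy]-3-methylbutanoyl chloride | CC(C)[C@@H](O[Si](C)(C)C(C)(C)C)C(=O)Cl | intermediate
24 | 3-{(1R,4aS,7S,7aR)-3-[(2R)-2-[(tert-butyldimethylsilyl)oxy]-3-methylbutanoyl]-4,7-dimethyl-1,4a,5,6,7,7a-hexahydrocyclopenta[c]pyran-1-yl}-4-methoxy-5-methyl-2H-chromen-2-one | CC1=C(C(=O)[C@H](O[Si](C)(C)C(C)(C)C)C(C)C)O[C@@H](c2c(OC)c3c(C)cccc3oc2=O)[C@H]2[C@@H]1CC[C@@H]2C | intermediate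
25 | lithium 4-olate of 26 | CC1=C(C(=O)[C@H](O[Si](C)(C)C(C)(C)C)C(C)C)O[C@@H](c2c([O-])c3c(C)cccc3oc2=O)[C@H]2[C@@H]1CC[C@@H]2C.[Li+] | intermediate
26 | 3-{(1R,4aS,7S,7aR)-3-[(2R)-2-[(tert-butyldimethylsilyl)oxy]-3-methylbutanoyl]-4,7-dimethyl-1,4a,5,6,7,7a-hexahydrocyclopenta[c]pyran-1-yl}-4-hydroxy-5-methyl-2H-chromen-2-one | CC1=C(C(=O)[C@H](O[Si](C)(C)C(C)(C)C)C(C)C)O[C@@H](c2c(O)c3c(C)cccc3oc2=O)[C@H]2[C@@H]1CC[C@@H]2C | intermediate
27 | CNP0214255.1, 4-hydroxy-3-{(1R,4aS,7S,7aR)-3-[(2R)-2-hydroxy-3-methylbutanoyl]-4,7-dimethyl-1,4a,5,6,7,7a-hexahydrocyclopenta[c]pyran-1-yl}-5-methyl-2H-chromen-2-one | CC1=C(C(=O)[C@H](O)C(C)C)O[C@@H](c2c(O)c3c(C)cccc3oc2=O)[C@H]2[C@@H]1CC[C@@H]2C | target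

**Totals**
Total step count: 17.
Longest linear sequence: 12 steps (steps 1–5, 9–12, 15–17).

**Steps most likely to fail**

**Step 9.**
- Risk: the addition may run stepwise through the transoid rotamer of the diene. The new C4=C4a bond would then form with the ester turned away from the C1 oxygen, and ring closure would stop.
- Risk: the exo preference at C1 may erode if the europium chelate is not maintained.

**Step 10.**
- Risk: hydrogen uptake by the tetrasubstituted enoate may be slow.
- Risk: adsorption may occur on the face opposite to H7a, because the C7 methyl group lies on the wanted face.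
- Risk: the activated C1–O2 bond may undergo hydrogenolysis on palladium.
- Fallback: it sets out from 16. LiOH (THF–H2O, 0 °C → rt) opens the δ-lactone to lithium (2Z)-2-{(2R,3S)-2-[(R)-hydroxy(4-methoxy-5-methyl-2-oxo-2H-chromen-3-yl)methyl]-3-methylcyclopentylidene}propanoate F1.
- In this monocyclic alkylidenecyclopentane, allylic strain with the carboxylate pushes the hydroxy(aryl)methyl group on C7a into a pseudoaxial position, where it blocks one face. Hydrogenation of 2-substituted alkylidenecyclopentanes from the free face to the cis-1,2 product is well known.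
- Hydrogenation of the salt (H2, Rh/Al2O3, MeOH–H2O) should give lithium (2S)-2-{(1S,2R,3S)-2-[(R)-hydroxy(4-methoxy-5-methyl-2-oxo-2H-chromen-3-yl)methyl]-3-methylcyclopentyl}propanoate F2.
- Acidification with dilute HCl relactonises it, and any opened coumarin ring recloses at the same time. The route is rejoined at 17.

**Step 15.**
- Risk: transmetalation between two hindered partners may be slow. That would leave time for decarbonylation of the acylpalladium species and for protodestannylation by traces of HCl from the acid chloride.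
- Fallback: it sets out from 23 and 20. The acid chloride is converted with 4-methylbenzenethiol and pyridine (CH2Cl2, 0 °C) into S-(4-methylphenyl) (2R)-2-[(tert-butyldimethylsilyl)oxy]-3-methylbutanethioate F3.
- F3 is coupled with stannane 20 in a Liebeskind–Srogl ketone synthesis (Pd2(dba)3, P(2-furyl)3, copper(I) diphenylphosphinate, THF, rt → 50 °C). This halide-free, copper-assisted thioester coupling is known to keep α-heteroatom stereocentres and avoids an acid-chloride-derived acylpalladium chloride. The route is rejoined at 24.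

**Further compounds**
F1 | step 10 | lithium (2Z)-2-{(2R,3S)-2-[(R)-hydroxy(4-methoxy-5-methyl-2-oxo-2H-chromen-3-yl)methyl]-3-methylcyclopentylidene}propanoate | C/C(C(=O)[O-])=C1\CC[C@H](C)[C@H]1[C@@H](O)c1c(OC)c2c(C)cccc2oc1=O.[Li+]
F2 | step 10 | lithium (2S)-2-{(1S,2R,3S)-2-[(R)-hydroxy(4-methoxy-5-methyl-2-oxo-2H-chromen-3-yl)methyl]-3-methylcyclopentyl}propanoate | C[C@H](C(=O)[O-])[C@H]1CC[C@H](C)[C@H]1[C@@H](O)c1c(OC)c2c(C)cccc2oc1=O.[Li+]
F3 | step 15 | S-(4-methylphenyl) (2R)-2-[(tert-butyldimethylsilyl)oxy]-3-methylbutanethioate | CC(C)[C@@H](O[Si](C)(C)C(C)(C)C)C(=O)Sc1ccc(C)cc1
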